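**Retrosynthetic overview**
1. Target ⇐ late-stage acylation, C9 reduction and 1,2-cis-dihydroxylation of trans-fused dienone 18; ring A is closed last by diene–ene metathesis (C1=C2).
2. The C10 quaternary centre of 17 ⇐ semipinacol 1,2-vinyl shift (C9→C10) in spiro-epoxy vinyl carbinol 16, which also delivers the free C14 hydroxyl and the C9 ketone.
3. 16 ⇐ α-methylene ketone 14 (vinyl addition, directed epoxidation) ⇐ enone 9 + (Z)-dienyl copper reagent from 2 + Mannich methylenation.
4. 9 ⇐ cyclohexenone by α′-selenenylation, rhodium-catalysed asymmetric isopropenylation (sets C7) and selenoxide elimination.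
5. Ring order: ring B (the cyclohexenone ring) comes first, ring A second.

Assumption: carbons carry their eventual eudesmane numbers throughout (ring B = C5–C10, C14 = CH2OH carbon on C10, isopropenyl on C7); α/β mean below/above the plane with ring A drawn on the left and C10 above C5.

Step 1
Reactants: 1 acrolein
Product: 2 (3Z)-4-iodopenta-1,3-diene
Conditions: EtPPh3I, n-BuLi, THF, 0 °C; I2, −78 °C; NaN(SiMe3)2, −20 °C; then 1, −78 °C to rt
Reagents that add atoms: ethyltriphenylphosphonium iodide CC[P+](c1ccccc1)(c1ccccc1)c1ccccc1.[I-]; iodine II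
Why: Stork–Zhao-type Wittig olefination with an α-iodo ylide gives the (Z)-vinyl iodide (iodine cis to the vinyl group) under kinetic control.

Step 2
Reactants: 3 cyclohex-2-en-1-one
Product: 5 (±)-6-(phenylselanyl)cyclohex-2-en-1-one, via lithium dienolate 4 (not isolated)
Conditions: LiN(i-Pr)2, THF, −78 °C; PhSeCl, −78 °C
Reagents that add atoms: phenylselenyl chloride Cl[Se]c1ccccc1
Why: Kinetic α′-deprotonation gives the cross-conjugated enolate, which is selenenylated at C6 (Reich α-selenenylation).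

Step 3
Reactants: 5 (±)-6-(phenylselanyl)cyclohex-2-en-1-one; 6 potassium trifluoro(prop-1-en-2-yl)borate
Product: 9 (5S)-5-(prop-1-en-2-yl)cyclohex-2-en-1-one, via selenide ketone 7 (not isolated), via selenoxide 8 (not isolated)
Conditions: [Rh(cod)2]BF4 (3 mol %), (S)-BINAP (3.3 mol %), toluene/H2O, 80 °C; then 30% H2O2, pyridine, CH2Cl2, 0 °C to rt
Reagents that add atoms: none
Why: Proposed new method: a Hayashi–Miyaura conjugate alkenylation run on an α′-selenenylated enone, in which catalyst-controlled carborhodation sets the S centre regardless of the remote racemic C–Se carbon, the chelating bisphosphine outcompetes the soft selenide for monovalent rhodium, and selenoxide syn-elimination then places the new enone only on the side remote from the isopropenyl group; the closest known chemistry is rhodium/BINAP 1,4-addition of alkenylboron reagents to cyclohexenone followed by Reich selenoxide elimination.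

Step 4
Reactants: 9 (5S)-5-(prop-1-en-2-yl)cyclohex-2-en-1-one; 2 (3Z)-4-iodopenta-1,3-diene
Product: 14 (3R,5S)-2-methylidene-3-[(2Z)-penta-2,4-dien-2-yl]-5-(prop-1-en-2-yl)cyclohexan-1-one, via dienyl Grignard 10 (not isolated), via silyl enol ether 11 (not isolated), via Mannich base 12 (not isolated), via methiodide 13 (not isolated)
Conditions: 2, i-PrMgCl·LiCl, THF, −40 °C; CuBr·SMe2 (10 mol %), Me3SiCl, 9, −78 °C; [CH2=NMe2]I, CH2Cl2, rt; MeI; aq. NaHCO3 (product used at once)
Reagents that add atoms: N,N-dimethylmethyleneiminium iodide C=[N+](C)C.[I-]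
Why: Copper-catalysed conjugate addition of the alkenyl Grignard (formed with retention by iodine–magnesium exchange) occurs anti to the C7 isopropenyl group and sets C5, and the regiodefined silyl enol ether then undergoes Mannich aminomethylation and Hofmann-type elimination to the α-methylene ketone.

Step 5
Reactants: 14 (3R,5S)-2-methylidene-3-[(2Z)-penta-2,4-dien-2-yl]-5-(prop-1-en-2-yl)cyclohexan-1-one
Product: 15 (5S)-1-ethenyl-2-methylidene-3-[(2Z)-penta-2,4-dien-2-yl]-5-(prop-1-en-2-yl)cyclohexan-1-ol (C9 vinyl β and OH α; vinyl trans to the C5 dienyl group)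
Conditions: CH2=CHMgBr, CeCl3, THF, −78 °C
Reagents that add atoms: vinylmagnesium bromide C=C[Mg]Br
Why: Organocerium 1,2-addition proceeds by equatorial attack on the conformer whose C5 dienyl group is axial (relief of allylic strain with the exocyclic methylene), so the vinyl group enters trans to the dienyl group.

Step 6
Reactants: 15 (5S)-1-ethenyl-2-methylidene-3-[(2Z)-penta-2,4-dien-2-yl]-5-(prop-1-en-2-yl)cyclohexan-1-ol
Product: 17 (5S)-2-ethenyl-2-(hydroxymethyl)-3-[(2Z)-penta-2,4-dien-2-yl]-5-(prop-1-en-2-yl)cyclohexan-1-one (C10 vinyl β and CH2OH α; vinyl trans to dienyl), via spiro-epoxy alcohol 16 (not isolated)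
Conditions: VO(acac)2 (5 mol %), t-BuOOH (1.1 equiv), CH2Cl2, 0 °C; Me2S; then ZnBr2, 0 °C to rt
Reagents that add atoms: tert-butyl hydroperoxide CC(C)(C)OO
Why: Hydroxyl-directed vanadium-catalysed epoxidation picks the 1,1-disubstituted allylic alkene and delivers oxygen syn to the α-hydroxyl, and the Lewis acid then triggers a semipinacol rearrangement in which the vinyl group anti to the C10–O bond shifts from C9 to C10 with inversion, setting the quaternary centre and unveiling the C9 ketone.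

Step 7
Reactants: 17 (5S)-2-ethenyl-2-(hydroxymethyl)-3-[(2Z)-penta-2,4-dien-2-yl]-5-(prop-1-en-2-yl)cyclohexan-1-one
Product: 18 trans-fused 8a-(hydroxymethyl)-5-methyl-3-(prop-1-en-2-yl)-3,4,4a,8a-tetrahydronaphthalen-1(2H)-one (4a-H β; 8a-CH2OH α; 3-isopropenyl β)
Conditions: second-generation Grubbs catalyst (5 mol %), CH2Cl2, 40 °C
Reagents that add atoms: none
Why: Ring-closing diene–ene metathesis between the C10 vinyl group and the terminal vinyl of the trans-disposed (Z)-dienyl group forms C1=C2 and the trans-fused ring A, the hindered isopropenyl group staying inert.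

Step 8
Reactants: 18 trans-fused 8a-(hydroxymethyl)-5-methyl-3-(prop-1-en-2-yl)-3,4,4a,8a-tetrahydronaphthalen-1(2H)-one
Product: 20 7α,8α-dihydroxy-8a-(hydroxymethyl)-5-methyl-3-(prop-1-en-2-yl)-3,4,4a,7,8,8a-hexahydronaphthalen-1(2H)-one (eudesmane 1α,2α,14-triol-9-one), via osmate ester 19 (not isolated)
Conditions: OsO4 (1.05 equiv), TMEDA, CH2Cl2, −78 °C; then aq. NaHSO3, THF, rt
Reagents that add atoms: osmium tetroxide O=[Os](=O)(=O)=O
Why: Donohoe-type hydrogen-bond-directed dihydroxylation, in which the axial C14 hydroxyl binds the OsO4·TMEDA complex and delivers it syn to the α face of the neighbouring C1=C2 bond, sets C1 and C2 in preference to the remote C3=C4 and isopropenyl alkenes.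

Step 9
Reactants: 20 eudesmane 1α,2α,14-triol-9-one
Product: 21 eudesma-3,11-diene-1α,2α,9β,14-tetraol (5βH; 7β-isopropenyl; 10α-CH2OH)
Conditions: Me4NBH(OAc)3, MeCN/AcOH, −20 °C to rt
Reagents that add atoms: none
Why: Evans–Saksena hydroxyl-directed reduction delivers hydride intramolecularly from boron bound to the α-face C14 (or C1) oxygen to the α face of the C9 ketone, giving the 9β alcohol anti to C14.

Step 10
Reactants: 21 eudesma-3,11-diene-1α,2α,9β,14-tetraol
Product: 22 14-O-tert-butyldimethylsilyl ether of 21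
Conditions: t-BuMe2SiCl (1.05 equiv), imidazole, DMF, 0 °C
Reagents that add atoms: tert-butyldimethylsilyl chloride CC(C)(C)[Si](C)(C)Cl
Why: Silylation is selective for the only primary hydroxyl (C14) over three hindered secondary ones.

Step 11
Reactants: 22 14-O-tert-butyldimethylsilyl ether of 21
Product: 24 1α-(3-methylbutanoyloxy)-14-(tert-butyldimethylsilyloxy)eudesma-3,11-diene-2α,9β-diol, via stannylene acetal 23 (not isolated)
Conditions: Bu2SnO, MeOH, reflux; then isovaleryl chloride (1.05 equiv), CH2Cl2, 0 °C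
Reagents that add atoms: isovaleryl chloride CC(C)CC(=O)Cl
Why: Stannylene-acetal-mediated monoacylation of the cis-1,2-diol takes place at the equatorial C1 oxygen and not at the pseudoaxial C2 oxygen, while the hindered axial 9β hydroxyl stays free.

Step 12
Reactants: 24 1α-(3-methylbutanoyloxy)-14-(tert-butyldimethylsilyloxy)eudesma-3,11-diene-2α,9β-diol
Product: 25 2α,9β-diacetoxy-1α-(3-methylbutanoyloxy)-14-(tert-butyldimethylsilyloxy)eudesma-3,11-diene
Conditions: Ac2O, Et3N, DMAP, CH2Cl2, 0 to 40 °C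
Reagents that add atoms: acetic anhydride CC(=O)OC(C)=O
Why: DMAP-catalysed acetylation esterifies the C2 hydroxyl at 0 °C and the axial C9 hydroxyl on warming, without touching any stereocentre.

Step 13
Reactants: 25 2α,9β-diacetoxy-1α-(3-methylbutanoyloxy)-14-(tert-butyldimethylsilyloxy)eudesma-3,11-diene
Product: 26 target CNP0257109.1 (2α,9β-diacetoxy-14-hydroxy-1α-(3-methylbutanoyloxy)eudesma-3,11-diene; 5βH; 7β-isopropenyl; 10α-CH2OH)
Conditions: HF·pyridine, pyridine/THF, 0 °C
Reagents that add atoms: none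
Why: Buffered fluoride desilylation frees the C14 hydroxyl under mildly acidic conditions that do not promote acyl migration from the C1 or C9 esters.

**Compound list**
1 | acrolein | C=CC=O | starting material
2 | (3Z)-4-iodopenta-1,3-diene | C=C/C=C(/C)I | intermediate
3 | cyclohex-2-en-1-one | O=C1C=CCCC1 | starting material
4 | lithium cyclohexa-1,5-dien-1-olate | [Li]OC1=CCCC=C1 | intermediate
5 | (±)-6-(phenylselanyl)cyclohex-2-en-1-one | O=C1C=CCCC1[Se]c1ccccc1 | intermediate
6 | potassium trifluoro(prop-1-en-2-yl)borate | C=C(C)[B-](F)(F)F.[K+] | starting material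
7 | (3S)-6-(phenylselanyl)-3-(prop-1-en-2-yl)cyclohexan-1-one (both C6 epimers) | C=C(C)[C@@H]1CC(=O)C(CC1)[Se]c1ccccc1 | intermediate
8 | (3S)-6-(benzeneseleninyl)-3-(prop-1-en-2-yl)cyclohexan-1-one | C=C(C)[C@@H]1CC(=O)C(CC1)[Se](=O)c1ccccc1 | intermediate
9 | (5S)-5-(prop-1-en-2-yl)cyclohex-2-en-1-one | C=C(C)[C@@H]1CC(=O)C=CC1 | intermediate
10 | [(2Z)-penta-2,4-dien-2-yl]magnesium chloride | C=C/C=C(/C)[Mg]Cl | intermediate
11 | trimethylsilyl enol ether of trans-3-[(2Z)-penta-2,4-dien-2-yl]-5-(prop-1-en-2-yl)cyclohexanone (5S) | C=C(C)[C@@H]1CC(O[Si](C)(C)C)=C[C@H](C1)/C(C)=C\C=C | intermediate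
12 | (5S)-2-[(dimethylamino)methyl]-3-[(2Z)-penta-2,4-dien-2-yl]-5-(prop-1-en-2-yl)cyclohexan-1-one (3,5-trans) | C=C(C)[C@@H]1CC(=O)C(CN(C)C)[C@H](C1)/C(C)=C\C=C | intermediate
13 | N-methyl quaternary ammonium iodide of 12 | C=C(C)[C@@H]1CC(=O)C(C[N+](C)(C)C)[C@H](C1)/C(C)=C\C=C.[I-] | intermediate
14 | (3R,5S)-2-methylidene-3-[(2Z)-penta-2,4-dien-2-yl]-5-(prop-1-en-2-yl)cyclohexan-1-one | C=C(C)[C@@H]1CC(=O)C(=C)[C@H](C1)/C(C)=C\C=C | intermediate
15 | (5S)-1-ethenyl-2-methylidene-3-[(2Z)-penta-2,4-dien-2-yl]-5-(prop-1-en-2-yl)cyclohexan-1-ol (vinyl β, OH α, vinyl trans to dienyl) | C=C(C)[C@@H]1C[C@](O)(C=C)C(=C)[C@H](C1)/C(C)=C\C=C | intermediate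
16 | 4-ethenyl-8-[(2Z)-penta-2,4-dien-2-yl]-6-(prop-1-en-2-yl)-1-oxaspiro[2.5]octan-4-ol (epoxide O α, syn to OH) | C=C(C)[C@@H]1C[C@](O)(C=C)[C@]2(CO2)[C@H](C1)/C(C)=C\C=C | intermediate
17 | (5S)-2-ethenyl-2-(hydroxymethyl)-3-[(2Z)-penta-2,4-dien-2-yl]-5-(prop-1-en-2-yl)cyclohexan-1-one (vinyl β, CH2OH α) | C=C(C)[C@@H]1CC(=O)[C@@](C=C)(CO)[C@H](C1)/C(C)=C\C=C | intermediate
18 | trans-fused 8a-(hydroxymethyl)-5-methyl-3-(prop-1-en-2-yl)-3,4,4a,8a-tetrahydronaphthalen-1(2H)-one | C=C(C)[C@@H]1CC(=O)[C@@]2(CO)[C@H](C1)C(C)=CC=C2 | intermediate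
19 | cyclic 1α,2α-osmate ester of 18, TMEDA adduct | C=C(C)[C@@H]1CC(=O)[C@@]2(CO)[C@H](C1)C(C)=C[C@@H]3O[Os](=O)(=O)O[C@H]23.CN(C)CCN(C)C | intermediate
20 | 1α,2α,14-trihydroxyeudesma-3,11-dien-9-one | C=C(C)[C@@H]1CC(=O)[C@@]2(CO)[C@H](C1)C(C)=C[C@H](O)[C@@H]2O | intermediate
21 | eudesma-3,11-diene-1α,2α,9β,14-tetraol | C=C(C)[C@@H]1C[C@H](O)[C@@]2(CO)[C@H](C1)C(C)=C[C@H](O)[C@@H]2O | intermediate
22 | 14-O-TBS ether of 21 | C=C(C)[C@@H]1C[C@H](O)[C@@]2(CO[Si](C)(C)C(C)(C)C)[C@H](C1)C(C)=C[C@H](O)[C@@H]2O | intermediate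
23 | 1α,2α-O-dibutylstannylene acetal of 22 | C=C(C)[C@@H]1C[C@H](O)[C@@]2(CO[Si](C)(C)C(C)(C)C)[C@H](C1)C(C)=C[C@@H]3O[Sn](CCCC)(CCCC)O[C@H]23 | intermediate
24 | 1α-isovalerate 2α,9β-diol 14-O-TBS ether | C=C(C)[C@@H]1C[C@H](O)[C@@]2(CO[Si](C)(C)C(C)(C)C)[C@H](C1)C(C)=C[C@H](O)[C@@H]2OC(=O)CC(C)C | intermediate
25 | 2α,9β-diacetate 1α-isovalerate 14-O-TBS ether | C=C(C)[C@@H]1C[C@H](OC(C)=O)[C@@]2(CO[Si](C)(C)C(C)(C)C)[C@H](C1)C(C)=C[C@H](OC(C)=O)[C@@H]2OC(=O)CC(C)C | intermediate
26 | CNP0257109.1 | C=C(C)[C@@H]1C[C@H](OC(C)=O)[C@@]2(CO)[C@H](C1)C(C)=C[C@H](OC(C)=O)[C@@H]2OC(=O)CC(C)C | target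

**Totals**
Total steps: 13. Longest linear sequence: 12 steps (3 → 26, steps 2–13); step 1 makes the side fragment 2.

**Steps most likely to fail**

Step 3 (the proposed new step). Selenium may bind or be cleaved by the rhodium catalyst, or the α-seleno ketone may not survive hot aqueous conditions. The fallback uses known chemistry, sets out from 3 and 6 and comes back at 9. Standard rhodium/(S)-BINAP 1,4-addition of 6 to 3 gives (3S)-3-(prop-1-en-2-yl)cyclohexan-1-one F1. Thermodynamic C-acylation on the less hindered α-carbon (NaH, diallyl carbonate, THF) gives allyl (4S)-2-oxo-4-(prop-1-en-2-yl)cyclohexane-1-carboxylate F2. Tsuji decarboxylative dehydrogenation (Pd(OAc)2, dppe, MeCN, 80 °C) then gives 9 with the same regiochemistry.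

Step 6 (with the facial selectivity it inherits from step 5). The epoxidation must choose the exocyclic methylene over the vinyl group. The vinyl shift also needs the conformer in which the axial vinyl group is syn to the axial isopropenyl group, so ring contraction by migration of C8 could compete. The fallback sets out from 9 (and 2) and comes back at 17. Morita–Baylis–Hillman hydroxymethylation of 9 (aq. CH2O, DMAP) gives (5S)-2-(hydroxymethyl)-5-(prop-1-en-2-yl)cyclohex-2-en-1-one F3, which is silylated (t-BuMe2SiCl, imidazole) to its TBS ether F4. Copper-catalysed conjugate addition of the Grignard reagent from 2 with Me3SiCl trapping, enolate regeneration (MeLi) and palladium-catalysed α-vinylation (vinyl bromide, Pd2(dba)3, P(t-Bu)3) anti to the dienyl group give the 14-O-TBS ether of 17 F5. Bu4NF then gives 17.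

Step 8. Osmylation must pick the C1=C2 bond of the diene and its α face. The fallback sets out from 18 and comes back at 25. Hydroxyl-directed epoxidation (VO(acac)2, t-BuOOH) gives the 1α,2α-epoxide of 18 F6. Pd(PPh3)4 with AcOH opens the vinyl epoxide at C2 with overall retention (double inversion through the π-allyl complex of divalent palladium) to give the 2α-acetoxy-1α,14-dihydroxy-9-ketone F7. Me4NBH(OAc)3 gives its 9β-alcohol F8, and t-BuMe2SiCl gives the 14-O-TBS ether F9. Isovaleryl chloride with DMAP acylates the C1 hydroxyl in preference to the hindered 9β hydroxyl to give the 1α-isovalerate 2α-acetate 9β-alcohol F10, and Ac2O/DMAP gives 25.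

**Further compounds**
F1 | step 3 | (3S)-3-(prop-1-en-2-yl)cyclohexan-1-one | C=C(C)[C@@H]1CC(=O)CCC1
F2 | step 3 | allyl (4S)-2-oxo-4-(prop-1-en-2-yl)cyclohexane-1-carboxylate | C=C(C)[C@@H]1CC(=O)C(CC1)C(=O)OCC=C
F3 | step 6 | (5S)-2-(hydroxymethyl)-5-(prop-1-en-2-yl)cyclohex-2-en-1-one | C=C(C)[C@@H]1CC(=O)C(CO)=CC1
F4 | step 6 | TBS ether of F3 | C=C(C)[C@@H]1CC(=O)C(CO[Si](C)(C)C(C)(C)C)=CC1
F5 | step 6 | 14-O-TBS ether of 17 | C=C(C)[C@@H]1CC(=O)[C@@](C=C)(CO[Si](C)(C)C(C)(C)C)[C@H](C1)/C(C)=C\C=C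
F6 | step 8 | 1α,2α-epoxide of 18 | C=C(C)[C@@H]1CC(=O)[C@@]2(CO)[C@H](C1)C(C)=C[C@@H]3O[C@H]23
F7 | step 8 | 2α-acetoxy-1α,14-dihydroxyeudesma-3,11-dien-9-one | C=C(C)[C@@H]1CC(=O)[C@@]2(CO)[C@H](C1)C(C)=C[C@H](OC(C)=O)[C@@H]2O
F8 | step 8 | 2α-acetoxyeudesma-3,11-diene-1α,9β,14-triol | C=C(C)[C@@H]1C[C@H](O)[C@@]2(CO)[C@H](C1)C(C)=C[C@H](OC(C)=O)[C@@H]2O
F9 | step 8 | 14-O-TBS ether of F8 | C=C(C)[C@@H]1C[C@H](O)[C@@]2(CO[Si](C)(C)C(C)(C)C)[C@H](C1)C(C)=C[C@H](OC(C)=O)[C@@H]2O
F10 | step 8 | 1α-isovalerate of F9 | C=C(C)[C@@H]1C[C@H](O)[C@@]2(CO[Si](C)(C)C(C)(C)C)[C@H](C1)C(C)=C[C@H](OC(C)=O)[C@@H]2OC(=O)CC(C)C
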